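**Retrosynthetic overview**

- Feature: both carbonyl carbons, the acyl carbon on C3 of the 2,3-dihydrobenzofuran and the terminal C=O of the propanoyl chain on C5, are bonded to a 2,4-dihydroxyphenyl ring. Each aryl–C(=O) bond is therefore the Fries isomer of a resorcinol monoester O–C(=O) bond, and target 14 is an isomer of diester 11.
- 14 ⇒ 11 by a twofold O→C acyl shift; 11 ⇒ tris-silyl ether 10 ⇒ diacid 8 + two molecules of mono-silylated resorcinol 9.
- 8 ⇒ dibenzyl ester 6 by one hydrogenation that saturates the side-chain C=C and frees both acids, so no hydroxide meets the C3–H/C2–O1 array.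
- 6 ⇒ 5 ⇒ racemic trans dimer 4 (resolution) ⇒ two molecules of benzyl 4-hydroxycinnamate 2 by Ag2O 8–5' oxidative coupling.
- Ring order: the benzene rings are bought; the dihydrofuran ring (C3–C3a, then O1–C2) is the only ring made, in step 2. The resorcinol rings are attached through O in step 6 and moved to C in step 8.

Key step: step 8

Remark: the fraction of step 3 with the (2S,3S) configuration is to be identified by electronic circular dichroism against the computed spectrum before it is carried on; phenol 9 is taken as a catalogue compound.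

**Route**

Step 1
Reactants: 1 (E)-4-hydroxycinnamic acid
Product: 2 benzyl (E)-3-(4-hydroxyphenyl)prop-2-enoate
Conditions: BnBr (1.05 equiv), KHCO3 (1.1 equiv), DMF, rt
Reagents that add atoms: benzyl bromide, BrCc1ccccc1
Why: Chemoselective SN2 O-alkylation of the carboxylate, since bicarbonate ionises only the acid and leaves the phenol free for the coupling that follows.

Step 2
Reactants: 2 benzyl (E)-3-(4-hydroxyphenyl)prop-2-enoate (two molecules)
Product: 4 racemic trans dimer benzyl (2RS,3RS)-5-[(E)-3-(benzyloxy)-3-oxoprop-1-enyl]-2-(4-hydroxyphenyl)-2,3-dihydro-1-benzofuran-3-carboxylate, via quinone methide phenol 3 (not isolated)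
Conditions: Ag2O (0.5 equiv), MeCN, rt, dark
Reagents that add atoms: none
Why: Biomimetic oxidative phenol coupling, in which Ag2O forms the phenoxyl radical, C8–C5' radical coupling and re-aromatisation give quinone methide 3, and intramolecular oxa-Michael addition of the new phenol to the methide carbon closes the furan ring with the C2 aryl and C3 ester anti (trans, racemic), as is established for alkyl 4-hydroxycinnamates; other coupling modes compete, so only a modest yield is expected.

Step 3
Reactants: 4 racemic trans dimer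
Product: 5 benzyl (2S,3S)-5-[(E)-3-(benzyloxy)-3-oxoprop-1-enyl]-2-(4-hydroxyphenyl)-2,3-dihydro-1-benzofuran-3-carboxylate
Conditions: preparative chiral SFC, amylose tris(3,5-dimethylphenylcarbamate) phase, CO2/MeOH
Reagents that add atoms: none
Why: Resolution by enantioselective chromatography on a polysaccharide phase, a standard separation for dihydrobenzofuran neolignan esters, which fixes the absolute configuration (2S,3S) without making or breaking a bond.

Step 4
Reactants: 5 (2S,3S) dimer dibenzyl ester
Product: 6 benzyl (2S,3S)-5-[(E)-3-(benzyloxy)-3-oxoprop-1-enyl]-2-[4-(tert-butyldimethylsilyloxy)phenyl]-2,3-dihydro-1-benzofuran-3-carboxylate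
Conditions: TBSCl, imidazole, DMF, rt
Reagents that add atoms: tert-butyldimethylsilyl chloride, CC(C)(C)[Si](C)(C)Cl
Why: Imidazole-promoted silylation of the only phenol, needed so that this phenol cannot compete in the later esterification, under a base too weak to deprotonate C3–H.

Step 5
Reactants: 6 silylated dibenzyl ester
Product: 8 (2S,3S)-5-(2-carboxyethyl)-2-[4-(tert-butyldimethylsilyloxy)phenyl]-2,3-dihydro-1-benzofuran-3-carboxylic acid, via saturated dibenzyl ester 7 (not isolated)
Conditions: H2 (1 atm), 10% Pd/C, EtOAc, rt, stopped after uptake of 3 equiv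
Reagents that add atoms: none
Why: Heterogeneous catalytic hydrogenation saturates the cinnamate C=C and then hydrogenolyses both benzyl esters under neutral conditions, with ethyl acetate (not methanol) to keep the aryl silyl ether and with the hindered, ring-bound secondary benzylic C2–O1 ether expected to survive at 1 atm.

Step 6
Reactants: 8 silylated diacid; 9 3-(tert-butyldimethylsilyloxy)phenol (2.5 equiv)
Product: 10 3-(tert-butyldimethylsilyloxy)phenyl (2S,3S)-2-[4-(tert-butyldimethylsilyloxy)phenyl]-5-{3-oxo-3-[3-(tert-butyldimethylsilyloxy)phenoxy]propyl}-2,3-dihydro-1-benzofuran-3-carboxylate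
Conditions: EDC·HCl (2.6 equiv), DMAP (0.2 equiv), CH2Cl2, 0 °C → rt
Reagents that add atoms: none
Why: Steglich esterification of both acids with the phenol, where low temperature and sub-stoichiometric DMAP limit ketene formation at the α-aryl C3 carboxyl and any C3 epimerisation would return to the favoured trans isomer.

Step 7
Reactants: 10 tris-silyl bis(aryl ester)
Product: 11 3-hydroxyphenyl (2S,3S)-2-(4-hydroxyphenyl)-5-[3-(3-hydroxyphenoxy)-3-oxopropyl]-2,3-dihydro-1-benzofuran-3-carboxylate
Conditions: HF·pyridine, pyridine, THF, 0 °C → rt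
Reagents that add atoms: none
Why: Fluoride cleavage of the three aryl Si–O bonds under acidic buffering releases neutral phenols instead of phenoxides, so the aryl esters should not be transacylated and C3–H is not deprotonated.

Step 8
Reactants: 11 bis(3-hydroxyphenyl) ester
Product: 14 target 3-[(2S,3S)-3-(2,4-dihydroxybenzoyl)-2-(4-hydroxyphenyl)-2,3-dihydro-1-benzofuran-5-yl]-1-(2,4-dihydroxyphenyl)propan-1-one, via side-chain ketone C3 ester 12 (not isolated), via C3 ketone side-chain ester 13 (not isolated)
Conditions: hν 254 nm (low-pressure Hg, quartz thin-film flow reactor), degassed MeCN (1 mM), −20 °C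
Reagents that add atoms: none
Why: Singlet excitation of each aryl ester homolyses the ArO–C(=O) bond to a solvent-caged acyl/3-hydroxyphenoxyl radical pair that recombines at a ring carbon, and tautomerisation of the resulting cyclohexadienone gives the hydroxyaryl ketone; the two esters react independently, so 12 and 13 both lead on to 14. The closest known reaction is the photo-Fries rearrangement of aryl alkanoates and of resorcinol monobenzoate to 2,4-dihydroxybenzophenone. No ring is closed and no stereocentre is made, and C2 and C3 keep their configuration because the radical centre is the acyl carbon and the medium is neutral. The regioselectivity needed is secured by the substrate, since recombination at C6 (ortho to the ester oxygen, para to the free hydroxyl) and at C4 (para to the ester oxygen) give the same 2,4-dihydroxybenzoyl group, and only C2, flanked by both oxygens, would give the wrong isomer. Cage recombination must also outrun decarbonylation of the C3 acyl radical to a secondary benzylic radical, which low temperature should favour because decarbonylation is activated and recombination is not. The product ketones dissipate light through their intramolecular hydrogen bond and are expected to be photostable but strongly absorbing, hence the dilute thin-film irradiation and a final chromatographic separation from 12 and 13.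

**Compound list**

1 | (E)-4-hydroxycinnamic acid | O=C(O)/C=C/c1ccc(O)cc1 | starting material
2 | benzyl (E)-3-(4-hydroxyphenyl)prop-2-enoate | O=C(/C=C/c1ccc(O)cc1)OCc1ccccc1 | intermediate
3 | quinone methide phenol, benzyl (E)-3-{3-[1-(benzyloxycarbonyl)-2-(4-oxocyclohexa-2,5-dien-1-ylidene)ethyl]-4-hydroxyphenyl}prop-2-enoate (racemic) | O=C1C=CC(=CC(C(=O)OCc2ccccc2)c2cc(/C=C/C(=O)OCc3ccccc3)ccc2O)C=C1 | intermediate (not isolated)
4 | benzyl (2RS,3RS)-5-[(E)-3-(benzyloxy)-3-oxoprop-1-enyl]-2-(4-hydroxyphenyl)-2,3-dihydro-1-benzofuran-3-carboxylate (trans racemate, both enantiomers written) | O=C(/C=C/c1ccc2c(c1)[C@H](C(=O)OCc1ccccc1)[C@@H](c1ccc(O)cc1)O2)OCc1ccccc1.O=C(/C=C/c1ccc2c(c1)[C@@H](C(=O)OCc1ccccc1)[C@H](c1ccc(O)cc1)O2)OCc1ccccc1 | intermediate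
5 | benzyl (2S,3S)-5-[(E)-3-(benzyloxy)-3-oxoprop-1-enyl]-2-(4-hydroxyphenyl)-2,3-dihydro-1-benzofuran-3-carboxylate | O=C(/C=C/c1ccc2c(c1)[C@H](C(=O)OCc1ccccc1)[C@@H](c1ccc(O)cc1)O2)OCc1ccccc1 | intermediate
6 | benzyl (2S,3S)-5-[(E)-3-(benzyloxy)-3-oxoprop-1-enyl]-2-[4-(tert-butyldimethylsilyloxy)phenyl]-2,3-dihydro-1-benzofuran-3-carboxylate | O=C(/C=C/c1ccc2c(c1)[C@H](C(=O)OCc1ccccc1)[C@@H](c1ccc(O[Si](C)(C)C(C)(C)C)cc1)O2)OCc1ccccc1 | intermediate
7 | benzyl (2S,3S)-5-[3-(benzyloxy)-3-oxopropyl]-2-[4-(tert-butyldimethylsilyloxy)phenyl]-2,3-dihydro-1-benzofuran-3-carboxylate | O=C(CCc1ccc2c(c1)[C@H](C(=O)OCc1ccccc1)[C@@H](c1ccc(O[Si](C)(C)C(C)(C)C)cc1)O2)OCc1ccccc1 | intermediate (not isolated)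
8 | (2S,3S)-5-(2-carboxyethyl)-2-[4-(tert-butyldimethylsilyloxy)phenyl]-2,3-dihydro-1-benzofuran-3-carboxylic acid | O=C(O)CCc1ccc2c(c1)[C@H](C(=O)O)[C@@H](c1ccc(O[Si](C)(C)C(C)(C)C)cc1)O2 | intermediate
9 | 3-(tert-butyldimethylsilyloxy)phenol | CC(C)(C)[Si](C)(C)Oc1cccc(O)c1 | starting material
10 | 3-(tert-butyldimethylsilyloxy)phenyl (2S,3S)-2-[4-(tert-butyldimethylsilyloxy)phenyl]-5-{3-oxo-3-[3-(tert-butyldimethylsilyloxy)phenoxy]propyl}-2,3-dihydro-1-benzofuran-3-carboxylate | O=C(CCc1ccc2c(c1)[C@H](C(=O)Oc1cccc(O[Si](C)(C)C(C)(C)C)c1)[C@@H](c1ccc(O[Si](C)(C)C(C)(C)C)cc1)O2)Oc1cccc(O[Si](C)(C)C(C)(C)C)c1 | intermediate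
11 | 3-hydroxyphenyl (2S,3S)-2-(4-hydroxyphenyl)-5-[3-(3-hydroxyphenoxy)-3-oxopropyl]-2,3-dihydro-1-benzofuran-3-carboxylate | O=C(CCc1ccc2c(c1)[C@H](C(=O)Oc1cccc(O)c1)[C@@H](c1ccc(O)cc1)O2)Oc1cccc(O)c1 | intermediate
12 | 3-hydroxyphenyl (2S,3S)-5-[3-(2,4-dihydroxyphenyl)-3-oxopropyl]-2-(4-hydroxyphenyl)-2,3-dihydro-1-benzofuran-3-carboxylate | O=C(CCc1ccc2c(c1)[C@H](C(=O)Oc1cccc(O)c1)[C@@H](c1ccc(O)cc1)O2)c1ccc(O)cc1O | intermediate (not isolated)
13 | 3-hydroxyphenyl 3-[(2S,3S)-3-(2,4-dihydroxybenzoyl)-2-(4-hydroxyphenyl)-2,3-dihydro-1-benzofuran-5-yl]propanoate | O=C(CCc1ccc2c(c1)[C@H](C(=O)c1ccc(O)cc1O)[C@@H](c1ccc(O)cc1)O2)Oc1cccc(O)c1 | intermediate (not isolated)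
14 | 3-[(2S,3S)-3-(2,4-dihydroxybenzoyl)-2-(4-hydroxyphenyl)-2,3-dihydro-1-benzofuran-5-yl]-1-(2,4-dihydroxyphenyl)propan-1-one | O=C(CCc1ccc2c(c1)[C@H](C(=O)c1ccc(O)cc1O)[C@@H](c1ccc(O)cc1)O2)c1ccc(O)cc1O | target

**Step count**

Total: 8 steps. Longest linear sequence: 8 steps (1 → 14).

**Steps most likely to fail**

Step 8. Decarbonylation of the C3 acyl radical may compete with cage recombination. The reaction may also stall at 12 and 13 as the product ketones screen the light, and light-induced homolysis of the benzylic C2–O1 bond may erode the trans configuration. The fallback replaces radical-pair recombination by ionic C-acylation of free resorcinol and sets out from 5. Hydrogenation of 5 itself (H2, Pd/C, EtOAc/THF) should give the unprotected diacid (2S,3S)-5-(2-carboxyethyl)-2-(4-hydroxyphenyl)-2,3-dihydro-1-benzofuran-3-carboxylic acid F1. Heating F1 with excess resorcinol in BF3·OEt2 at about 80 °C, the standard Friedel–Crafts route from free acids to 2,4-dihydroxyphenyl ketones, at the lowest temperature that gives conversion, should acylate resorcinol at C4 twice and come back to the route at 14.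

Step 7. Fluoride or a liberated phenoxide may transacylate or cleave the two aryl esters while three aryl silyl ethers are removed. The fallback carries the one silyl ether through the photochemical step and removes it when no ester is left; it sets out from 8. Steglich esterification of 8 with a large excess of unprotected resorcinol should give 3-hydroxyphenyl (2S,3S)-2-[4-(tert-butyldimethylsilyloxy)phenyl]-5-[3-(3-hydroxyphenoxy)-3-oxopropyl]-2,3-dihydro-1-benzofuran-3-carboxylate F2. Irradiation as in step 8 should give the silyl ether of the target, 3-{(2S,3S)-2-[4-(tert-butyldimethylsilyloxy)phenyl]-3-(2,4-dihydroxybenzoyl)-2,3-dihydro-1-benzofuran-5-yl}-1-(2,4-dihydroxyphenyl)propan-1-one F3, and HF·pyridine then returns to the route at 14.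

Step 6. Activation of the hindered α-aryl C3 carboxyl may lead to ketene formation or to rearrangement of the O-acylisourea to an N-acylurea before the weakly nucleophilic phenol attacks. The fallback reverses the polarity and goes from 8 directly to 10 by copper-mediated Chan–Lam O-arylation of both carboxylic acids with 3-(tert-butyldimethylsilyloxy)phenylboronic acid (Cu(OTf)2, urea, EtOAc, air, 60 °C). The carboxylate acts as the nucleophile, so the C3 carbonyl is never activated; this fallback makes no new compound (F0).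

**Further compounds**

F1 | step 8 | (2S,3S)-5-(2-carboxyethyl)-2-(4-hydroxyphenyl)-2,3-dihydro-1-benzofuran-3-carboxylic acid | O=C(O)CCc1ccc2c(c1)[C@H](C(=O)O)[C@@H](c1ccc(O)cc1)O2
F2 | step 7 | 3-hydroxyphenyl (2S,3S)-2-[4-(tert-butyldimethylsilyloxy)phenyl]-5-[3-(3-hydroxyphenoxy)-3-oxopropyl]-2,3-dihydro-1-benzofuran-3-carboxylate | O=C(CCc1ccc2c(c1)[C@H](C(=O)Oc1cccc(O)c1)[C@@H](c1ccc(O[Si](C)(C)C(C)(C)C)cc1)O2)Oc1cccc(O)c1
F3 | step 7 | 3-{(2S,3S)-2-[4-(tert-butyldimethylsilyloxy)phenyl]-3-(2,4-dihydroxybenzoyl)-2,3-dihydro-1-benzofuran-5-yl}-1-(2,4-dihydroxyphenyl)propan-1-one | O=C(CCc1ccc2c(c1)[C@H](C(=O)c1ccc(O)cc1O)[C@@H](c1ccc(O[Si](C)(C)C(C)(C)C)cc1)O2)c1ccc(O)cc1O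
F0 | step 6 | none | none
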